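## The problem

The target 15 is an aryltetralin cyclolignan. Ring A is the fused benzene ring (C4a, C5–C8, C8a) with methoxy groups on C6 and C8 and a free hydroxyl on C7; ring B is the saturated ring C1–C4; ring C is the 4-hydroxy-3-methoxyphenyl group on C1; C9 and C9' are the hydroxymethyl carbons on C2 and C3. Ring B carries three contiguous stereocentres, C1 (R), C2 (S) and C3 (S), in the trans,trans array: ring C and C9' lie on one face, C9 on the other. The bond that resists closure is C1–C8a. It makes C1 a diarylmethine pressed against the C8 methoxy group, and this peri contact pushes ring C pseudoaxial, so an equilibration at C3 cannot be trusted to give the trans,trans isomer. C2 is bonded to both other centres and can control them: a bond made at C1 and a bond made at C3, each anti to the C2 substituent, give the whole array from one reagent-controlled centre. The groups at risk are the two free phenols (oxidation, quinone methide formation), the electron-rich C1–H, and the 1,4-diol, which closes to a tetrahydrofuran in strong acid. The feature that opens the plan is the 1,3-relationship of C1 and C3 across C2: C1 is benzylic and para to the C4' oxygen of ring C (a donor carbon), and C3 can carry two carbonyl groups, C9' as an ester and C4 as a ring A aryl ketone (an acceptor carbon). A C1–C3 bond therefore defines a donor–acceptor cyclopropane C1–C2–C3, whose strain-driven heterolysis puts a cation on C1 next to C8a, a ring A carbon ortho to the C8 and para to the C6 methoxy group, with an equivalent twin on the other side of the aroyl group.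

## Retrosynthesis

15 from 14. No skeletal bond is cut. The two primary alcohols are taken back to methyl esters, so that C3 can be an acceptor carbon earlier in the route. The forward step is a hydride reduction that must not epimerize C2 or C3.

14 from 12 (through 13). The C3–H and C4–H bonds and the two phenolic O–H bonds are taken back to a C3=C4 enol triflate and two benzyl ethers. This is preferred to its neighbours: protonation of a C3 enolate would occur anti to the C2 substituent and give the 2,3-cis isomer, and equilibration of the diester is unsafe because of the peri contact. The forward step must deliver hydrogen to C3 from the face opposite ring C.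

12 from 11. The triflate is taken back to the β-keto ester 11, whose C3 is an enol carbon; whatever configuration C3 has in 11 is erased.

11 from 9 (key disconnection). The C1–C8a bond is cut and C1 is reconnected to C3, giving cyclopropane 9. The neighbouring cut, C1–C8a from an open-chain benzylic alcohol, needs C2 and C3 both set beforehand and a chain built bond by bond. Tying C9 and C9' into a lactone before the opening was also set aside: it would hold C9 in the plane of ring B and force ring C pseudoequatorial against the C8 methoxy group in the trans transition state. Cyclopropane 9 already holds every carbon of 15, has one ring instead of three, and only one of its three stereocentres (C2) has to be right. The forward reaction must cleave C1–C3 and not C1–C2, arylate C1 at carbon and not at the enolate oxygen, form C1 trans to C2, and leave C2 untouched.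

9 from 7, and 7 from 4 and 6. The C2 ester is taken back to an aldehyde, and the C1–C3 and C2–C3 bonds of the cyclopropane are cut. This gives two achiral fragments of similar size, the enal 6 (C1, C2, C9, ring C) and the bromo keto ester 4 (C3, C9', C4, ring A). The forward step is an amine-catalysed Michael-initiated ring closure that sets C2 through the catalyst-controlled addition at C1 and a trans ring closure.

4 from 1, and 6 from 5. Bromination, Claisen condensation and benzylation lead back to acetosyringone 1 through 3 and 2; benzylation leads back to coniferaldehyde 5. Both are commercial lignin-derived phenols.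

## Roads not taken

Alternative 1: the most obvious cut is C1–C8a at the alcohol oxidation level. The forward key step is an acid-mediated Friedel–Crafts cyclization of the benzylic alcohol A1, a trans-α-benzyl-β-(hydroxybenzyl)butyrolactone built by conjugate addition and alkylation on a chiral butenolide. It forms the same bond as the chosen plan, but C2 and C3 must both be set before the cyclization with stoichiometric chirality, and the three carbon–carbon bonds of the chain are made in separate operations. The chosen plan sets one centre catalytically, makes the whole skeleton from two fragments in one step, and lets all cyclopropane diastereomers converge.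

Alternative 2: cut C1–C2 and C3–C4. The forward key step is a Diels–Alder reaction of the o-quinodimethane A3, released from sulfone A2 by loss of SO2, with a fumaric diester. The aryl group of A3 must turn outward directly beside the methoxy group that becomes the C8 substituent, so the diene geometry is not secured. A trans dienophile places one ester endo and one exo, so the C1/C2 relationship is not controlled, and absolute control needs an auxiliary. A2 is a hexasubstituted benzene that costs several steps before any stereocentre exists.

Alternative 3: cut C2–C3 and C1–C8a in the biomimetic sense. The forward key step is a one-electron oxidative cross-coupling of the guaiacyl and syringyl hydroxycinnamic esters to the dihydronaphthalene A4. It is the shortest road, but nothing in the substrates favours cross-coupling over homo-coupling or decides which ring closes onto which benzylic carbon, and the product is racemic with no handle for the absolute configuration.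

Key step: step 7

Remark on the chemistry: 7, 8 and 9 are carried as a mixture of epimers at the quaternary cyclopropane carbon (undefined in their SMILES), because step 7 makes this carbon planar; 11 is a tautomeric mixture written as its enol.

## Steps

Step 1
Reactants: 1 1-(4-hydroxy-3,5-dimethoxyphenyl)ethan-1-one (acetosyringone)
Product: 2 1-[4-(benzyloxy)-3,5-dimethoxyphenyl]ethan-1-one
Conditions: BnBr, K2CO3, DMF, 60 °C
Reagents that add atoms: benzyl bromide, BrCc1ccccc1
Why: Williamson ether synthesis on the phenoxide, which is alkylated in DMF despite its two flanking methoxy groups; the benzyl ether survives base, Lewis acid and triflation and is removed in step 9.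

Step 2
Reactants: 2 1-[4-(benzyloxy)-3,5-dimethoxyphenyl]ethan-1-one
Product: 3 methyl 3-[4-(benzyloxy)-3,5-dimethoxyphenyl]-3-oxopropanoate
Conditions: NaH, (MeO)2CO, THF, reflux; then AcOH
Reagents that add atoms: dimethyl carbonate, COC(=O)OC
Why: Crossed Claisen condensation of the methyl ketone enolate with non-enolizable dimethyl carbonate, driven by formation of the sodium enolate of the β-keto ester.

Step 3
Reactants: 3 methyl 3-[4-(benzyloxy)-3,5-dimethoxyphenyl]-3-oxopropanoate
Product: 4 methyl 3-[4-(benzyloxy)-3,5-dimethoxyphenyl]-2-bromo-3-oxopropanoate (racemic)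
Conditions: NBS (1.05 equiv), NH4OAc (cat.), Et2O, 25 °C
Reagents that add atoms: N-bromosuccinimide, O=C1CCC(=O)N1Br
Why: Electrophilic α-bromination of the 1,3-dicarbonyl enol, which is far more nucleophilic than ring A, whose free positions are deactivated by the aroyl carbonyl; one equivalent of NBS limits dibromination.

Step 4
Reactants: 5 (E)-3-(4-hydroxy-3-methoxyphenyl)prop-2-enal (coniferaldehyde)
Product: 6 (E)-3-[4-(benzyloxy)-3-methoxyphenyl]prop-2-enal
Conditions: BnBr, K2CO3, acetone, reflux
Reagents that add atoms: benzyl bromide, BrCc1ccccc1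
Why: Williamson ether synthesis; the weak base leaves the enal untouched, and the capped phenol restores the electrophilicity that the iminium step needs.

Step 5
Reactants: 4 methyl 3-[4-(benzyloxy)-3,5-dimethoxyphenyl]-2-bromo-3-oxopropanoate; 6 (E)-3-[4-(benzyloxy)-3-methoxyphenyl]prop-2-enal
Product: 7 methyl (2R,3S)-1-[4-(benzyloxy)-3,5-dimethoxybenzoyl]-2-[4-(benzyloxy)-3-methoxyphenyl]-3-formylcyclopropane-1-carboxylate
Conditions: (R)-2-[diphenyl(trimethylsilyloxy)methyl]pyrrolidine (20 mol%), 2,6-lutidine (1.1 equiv), CH2Cl2, 0 → 25 °C
Reagents that add atoms: none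
Why: Michael-initiated ring closure under iminium–enamine catalysis, the organocatalytic cyclopropanation of enals with 2-bromo-1,3-dicarbonyl compounds: the enol of 4 adds to the aryl-bearing carbon of the E-iminium ion of 6 on the face left open by the diphenyl(silyloxy)methyl group of the (R)-amine. The resulting enamine then displaces bromide (3-exo-tet) and sets the formyl carbon, the future C2, trans to the aryl group. The quaternary carbon is not controlled and need not be.

Step 6
Reactants: 7 methyl (2R,3S)-1-[4-(benzyloxy)-3,5-dimethoxybenzoyl]-2-[4-(benzyloxy)-3-methoxyphenyl]-3-formylcyclopropane-1-carboxylate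
Product: 9 dimethyl (2S,3R)-1-[4-(benzyloxy)-3,5-dimethoxybenzoyl]-3-[4-(benzyloxy)-3-methoxyphenyl]cyclopropane-1,2-dicarboxylate, via cyclopropanecarboxylic acid 8 (not isolated)
Conditions: NaClO2, NaH2PO4, 2-methyl-2-butene, t-BuOH–H2O, 0 → 25 °C; then TMSCHN2, PhMe–MeOH, 0 °C
Reagents that add atoms: sodium chlorite, [Na+].[O-]Cl=O; trimethylsilyldiazomethane, C[Si](C)(C)C=[N+]=[N-]
Why: Pinnick oxidation is selective for the aldehyde, with the alkene scavenging hypochlorous acid so that the electron-rich rings are spared, and the diazoalkane esterifies without base, so the C2 centre is not touched. The aldehyde, which would not survive the Lewis acid of step 7, becomes the C9 ester.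

Step 7
Reactants: 9 dimethyl (2S,3R)-1-[4-(benzyloxy)-3,5-dimethoxybenzoyl]-3-[4-(benzyloxy)-3-methoxyphenyl]cyclopropane-1,2-dicarboxylate
Product: 11 dimethyl (1R,2S)-7-(benzyloxy)-1-[4-(benzyloxy)-3-methoxyphenyl]-4-hydroxy-6,8-dimethoxy-1,2-dihydronaphthalene-2,3-dicarboxylate (enol tautomer of the 4-oxo-tetralin diester), via ring-opened cation-enolate zwitterion 10 (not isolated)
Conditions: In(OTf)3 (20 mol%), ClCH2CH2Cl, 25 → 60 °C
Reagents that add atoms: none
Why: In(OTf)3 chelates the ketone and the C9' ester on C3, and heterolysis of the strained C1–C3 bond gives zwitterion 10, a para-benzyloxybenzylic cation at C1 and an indium 1,3-dicarbonyl enolate at C3–C4; C8a of ring A then attacks C1 and the arenium proton ends on the enolate. The closest known reaction type is the Lewis-acid ring-opening cyclization of aryl 2-arylcyclopropyl ketones to 4-aryl-1-tetralones (formal homo-Nazarov cyclization), which runs catalytically on keto-ester-activated cyclopropanes. Ring B closes as a six-membered ring by Friedel–Crafts alkylation, 6-exo-trig on the C1=C1' bond of the quinone-methide form of the cation and endo with respect to ring A. C1 is controlled by C2: in the half-chair transition state the C2 ester is pseudoaxial to avoid the substituent on planar C3, ring C is pseudoaxial to avoid the C8 methoxy group, and the two are anti, so C1 forms R, trans to C2. Both epimers at the quaternary carbon of 9, and any cis isomer at C1, give the same 10 and so the same 11, while C2 is carried through because none of its bonds is broken. The step needs cleavage of C1–C3 and not C1–C2, which the two chelating acceptors on C3 against one on C2 secure, and arylation at one site, which the equivalence of the two ortho positions of ring A, each ortho to one and para to the other methoxy group, secures; in 10 ring A sits on an enolate carbon, not a ketone, and is not deactivated. Attack of the enolate oxygen on C1 (dihydrofuran formation) is reversible under the Lewis acid and the arylation is not, so the mixture should drain to 11.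

Step 8
Reactants: 11 dimethyl (1R,2S)-7-(benzyloxy)-1-[4-(benzyloxy)-3-methoxyphenyl]-4-hydroxy-6,8-dimethoxy-1,2-dihydronaphthalene-2,3-dicarboxylate
Product: 12 dimethyl (1R,2S)-7-(benzyloxy)-1-[4-(benzyloxy)-3-methoxyphenyl]-6,8-dimethoxy-4-[(trifluoromethanesulfonyl)oxy]-1,2-dihydronaphthalene-2,3-dicarboxylate
Conditions: Tf2O, i-Pr2NEt, CH2Cl2, −78 → 0 °C
Reagents that add atoms: trifluoromethanesulfonic anhydride, O=S(=O)(OS(=O)(=O)C(F)(F)F)C(F)(F)F
Why: O-sulfonylation of the β-keto ester enol; the hindered amine at low temperature does not deprotonate C2. The triflate fixes the C3=C4 double bond and turns the C4 oxygen into a leaving group.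

Step 9
Reactants: 12 dimethyl (1R,2S)-7-(benzyloxy)-1-[4-(benzyloxy)-3-methoxyphenyl]-6,8-dimethoxy-4-[(trifluoromethanesulfonyl)oxy]-1,2-dihydronaphthalene-2,3-dicarboxylate
Product: 14 dimethyl (1R,2S,3S)-7-hydroxy-1-(4-hydroxy-3-methoxyphenyl)-6,8-dimethoxy-1,2,3,4-tetrahydronaphthalene-2,3-dicarboxylate, via dihydronaphthalene diester 13 (not isolated)
Conditions: H2 (3 atm), 10% Pd/C, NaHCO3, MeOH–EtOAc, 25 °C
Reagents that add atoms: none
Why: Hydrogenolysis of the vinyl triflate (insertion of zerovalent palladium into the C4–O bond, then hydride transfer) gives 13, and the same catalyst cleaves the two benzyl ethers. The C3=C4 bond of 13 is hydrogenated from the face opposite the pseudoaxial ring C on C1, the usual facial preference of trans-1-aryl-1,2-dihydronaphthalenes, which places the C3 ester cis to ring C and trans to the C2 ester (C3 = S). NaHCO3 takes up the triflic acid.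

Step 10
Reactants: 14 dimethyl (1R,2S,3S)-7-hydroxy-1-(4-hydroxy-3-methoxyphenyl)-6,8-dimethoxy-1,2,3,4-tetrahydronaphthalene-2,3-dicarboxylate
Product: 15 (1R,2S,3S)-1-(4-hydroxy-3-methoxyphenyl)-2,3-bis(hydroxymethyl)-6,8-dimethoxy-1,2,3,4-tetrahydronaphthalen-7-ol (target, CNP0325829.1)
Conditions: LiAlH4 (excess), THF, 0 °C → reflux; then KNaC4H4O6 (aq.)
Reagents that add atoms: none
Why: Hydride reduction of both methyl esters to the primary alcohols C9 and C9', with the phenols carried as aluminium phenoxides. Reduction of the esters is faster than their enolization, so C2 and C3 keep their configuration, and the tartrate work-up avoids acid that would close the 1,4-diol to a tetrahydrofuran.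

## Compound list

1 | 1-(4-hydroxy-3,5-dimethoxyphenyl)ethan-1-one (acetosyringone) | CC(=O)c1cc(OC)c(O)c(OC)c1 | starting material
2 | 1-[4-(benzyloxy)-3,5-dimethoxyphenyl]ethan-1-one | CC(=O)c1cc(OC)c(OCc2ccccc2)c(OC)c1 | intermediate
3 | methyl 3-[4-(benzyloxy)-3,5-dimethoxyphenyl]-3-oxopropanoate | COC(=O)CC(=O)c1cc(OC)c(OCc2ccccc2)c(OC)c1 | intermediate
4 | methyl 3-[4-(benzyloxy)-3,5-dimethoxyphenyl]-2-bromo-3-oxopropanoate (racemic) | COC(=O)C(Br)C(=O)c1cc(OC)c(OCc2ccccc2)c(OC)c1 | intermediate
5 | (E)-3-(4-hydroxy-3-methoxyphenyl)prop-2-enal (coniferaldehyde) | COc1cc(/C=C/C=O)ccc1O | starting material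
6 | (E)-3-[4-(benzyloxy)-3-methoxyphenyl]prop-2-enal | COc1cc(/C=C/C=O)ccc1OCc1ccccc1 | intermediate
7 | methyl (2R,3S)-1-[4-(benzyloxy)-3,5-dimethoxybenzoyl]-2-[4-(benzyloxy)-3-methoxyphenyl]-3-formylcyclopropane-1-carboxylate (both epimers at C1) | O=C[C@H]1[C@H](c2ccc(OCc3ccccc3)c(OC)c2)C1(C(=O)OC)C(=O)c1cc(OC)c(OCc2ccccc2)c(OC)c1 | intermediate
8 | (1S,3R)-2-[4-(benzyloxy)-3,5-dimethoxybenzoyl]-3-[4-(benzyloxy)-3-methoxyphenyl]-2-(methoxycarbonyl)cyclopropane-1-carboxylic acid (both epimers at C2; formed and consumed in step 6) | OC(=O)[C@H]1[C@H](c2ccc(OCc3ccccc3)c(OC)c2)C1(C(=O)OC)C(=O)c1cc(OC)c(OCc2ccccc2)c(OC)c1 | intermediate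
9 | dimethyl (2S,3R)-1-[4-(benzyloxy)-3,5-dimethoxybenzoyl]-3-[4-(benzyloxy)-3-methoxyphenyl]cyclopropane-1,2-dicarboxylate (both epimers at C1) | COC(=O)[C@H]1[C@H](c2ccc(OCc3ccccc3)c(OC)c2)C1(C(=O)OC)C(=O)c1cc(OC)c(OCc2ccccc2)c(OC)c1 | intermediate
10 | ring-opened zwitterion: 4-(benzyloxy)-3-methoxybenzylic cation at C1, indium-bound enolate of the β-keto ester at C3–C4, C2 intact (written metal-free; formed and consumed in step 7) | COC(=O)C(=C([O-])c1cc(OC)c(OCc2ccccc2)c(OC)c1)[C@H]([CH+]c1ccc(OCc2ccccc2)c(OC)c1)C(=O)OC | intermediate
11 | dimethyl (1R,2S)-7-(benzyloxy)-1-[4-(benzyloxy)-3-methoxyphenyl]-4-hydroxy-6,8-dimethoxy-1,2-dihydronaphthalene-2,3-dicarboxylate (enol tautomer of the 4-oxo-tetralin diester) | COc1cc([C@@H]2c3c(cc(OC)c(OCc4ccccc4)c3OC)C(O)=C(C(=O)OC)[C@H]2C(=O)OC)ccc1OCc1ccccc1 | intermediate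
12 | dimethyl (1R,2S)-7-(benzyloxy)-1-[4-(benzyloxy)-3-methoxyphenyl]-6,8-dimethoxy-4-[(trifluoromethanesulfonyl)oxy]-1,2-dihydronaphthalene-2,3-dicarboxylate | COc1cc([C@@H]2c3c(cc(OC)c(OCc4ccccc4)c3OC)C(OS(=O)(=O)C(F)(F)F)=C(C(=O)OC)[C@H]2C(=O)OC)ccc1OCc1ccccc1 | intermediate
13 | dimethyl (1R,2S)-7-(benzyloxy)-1-[4-(benzyloxy)-3-methoxyphenyl]-6,8-dimethoxy-1,2-dihydronaphthalene-2,3-dicarboxylate (formed and consumed in step 9) | COc1cc([C@@H]2c3c(cc(OC)c(OCc4ccccc4)c3OC)C=C(C(=O)OC)[C@H]2C(=O)OC)ccc1OCc1ccccc1 | intermediate
14 | dimethyl (1R,2S,3S)-7-hydroxy-1-(4-hydroxy-3-methoxyphenyl)-6,8-dimethoxy-1,2,3,4-tetrahydronaphthalene-2,3-dicarboxylate | COc1cc([C@@H]2c3c(cc(OC)c(O)c3OC)C[C@H](C(=O)OC)[C@H]2C(=O)OC)ccc1O | intermediate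
15 | (1R,2S,3S)-1-(4-hydroxy-3-methoxyphenyl)-2,3-bis(hydroxymethyl)-6,8-dimethoxy-1,2,3,4-tetrahydronaphthalen-7-ol | COc1cc([C@@H]2c3c(cc(OC)c(O)c3OC)C[C@H](CO)[C@H]2CO)ccc1O | target

## Step count and risks

Total: 10 steps. Longest linear sequence: 9 steps (steps 1, 2, 3, 5, 6, 7, 8, 9, 10); step 4 is a one-step branch.

Step 7 (key step). Three things may go wrong. The enolate oxygen may add to the C1 cation faster than C8a does and the dihydrofuran may fail to re-open. Proton loss from C2 next to the cation would erase the only catalyst-set centre. The Lewis acid may strip a benzyl ether. Fallback: ring opening and arylation are decoupled. Starting from 9, a catalytic amount of Sc(OTf)3 in methanol should open the cyclopropane at C1 to the benzylic methyl ether, dimethyl (3R)-2-[4-(benzyloxy)-3,5-dimethoxybenzoyl]-3-{[4-(benzyloxy)-3-methoxyphenyl](methoxy)methyl}butanedioate F1. Ionizing F1 with CF3CO2H in CH2Cl2 at low temperature then runs the arylation as a classical Brønsted-acid benzylic cation cyclization on the enol form of the keto ester, and the route is rejoined at 11.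

Step 9. Hydrogen delivery to C3=C4 may show poor facial selectivity, because the pseudoaxial C2 ester shields the face opposite ring C, and the triflate hydrogenolysis may stop short. Fallback: the stereo-defining hydrogenation is changed from a sterically controlled to a hydroxyl-directed one. Starting from 12, Pd(OAc)2/PPh3 with HCO2H and Et3N in DMF gives 13 as an isolated compound. i-Bu2AlH in CH2Cl2 at −78 °C reduces both esters to {(1R,2S)-7-(benzyloxy)-1-[4-(benzyloxy)-3-methoxyphenyl]-6,8-dimethoxy-1,2-dihydronaphthalene-2,3-diyl}dimethanol F2. Hydrogenation of F2 with [Ir(cod)(PCy3)(py)]PF6 in CH2Cl2 is directed by the C9 hydroxyl on the face opposite ring C and gives {(1R,2S,3S)-7-(benzyloxy)-1-[4-(benzyloxy)-3-methoxyphenyl]-6,8-dimethoxy-1,2,3,4-tetrahydronaphthalene-2,3-diyl}dimethanol F3. Hydrogenolysis of the benzyl ethers (H2, Pd/C) rejoins the route at 15.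

Step 5. Iminium formation and conjugate addition may be slow with the electron-rich enal; the ring closure may go through oxygen; the amine may re-open the product; a reversible Michael step may erode the enantiomeric purity. Fallback: carbon–carbon bond formation and halogenation are separated. Starting from 3 and 6, the same amine with benzoic acid as co-catalyst should give the Michael adduct methyl (3S)-2-[4-(benzyloxy)-3,5-dimethoxybenzoyl]-3-[4-(benzyloxy)-3-methoxyphenyl]-5-oxopentanoate F4, in equilibrium with its cyclic hemiacetal. NBS brominates the dicarbonyl carbon to methyl (3R)-2-[4-(benzyloxy)-3,5-dimethoxybenzoyl]-3-[4-(benzyloxy)-3-methoxyphenyl]-2-bromo-5-oxopentanoate F5. The amine and 2,6-lutidine then close the ring through the enamine, and the route is rejoined at 7.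

Step 8. The base may move the double bond into conjugation with both esters, after which aromatization would destroy C1 and C2; C2 may epimerize; triflation may occur at carbon. Fallback: the enol is not sulfonylated at all. Starting from 11, NaBH4 in MeOH at −20 °C gives the benzylic alcohol dimethyl (1R,2S)-7-(benzyloxy)-1-[4-(benzyloxy)-3-methoxyphenyl]-4-hydroxy-6,8-dimethoxy-1,2,3,4-tetrahydronaphthalene-2,3-dicarboxylate F6. A catalytic amount of p-TsOH in toluene at 80 °C dehydrates F6 through the para-alkoxybenzylic C4 cation. The route is rejoined at 13, which the conditions of step 9 convert into 14.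

## Further compounds

F1 | step 7 | dimethyl (3R)-2-[4-(benzyloxy)-3,5-dimethoxybenzoyl]-3-{[4-(benzyloxy)-3-methoxyphenyl](methoxy)methyl}butanedioate (epimers at C2 and at the methoxy-bearing carbon) | COC(=O)C(C(=O)c1cc(OC)c(OCc2ccccc2)c(OC)c1)[C@H](C(OC)c1ccc(OCc2ccccc2)c(OC)c1)C(=O)OC
F2 | step 9 | {(1R,2S)-7-(benzyloxy)-1-[4-(benzyloxy)-3-methoxyphenyl]-6,8-dimethoxy-1,2-dihydronaphthalene-2,3-diyl}dimethanol | COc1cc([C@@H]2c3c(cc(OC)c(OCc4ccccc4)c3OC)C=C(CO)[C@H]2CO)ccc1OCc1ccccc1
F3 | step 9 | {(1R,2S,3S)-7-(benzyloxy)-1-[4-(benzyloxy)-3-methoxyphenyl]-6,8-dimethoxy-1,2,3,4-tetrahydronaphthalene-2,3-diyl}dimethanol | COc1cc([C@@H]2c3c(cc(OC)c(OCc4ccccc4)c3OC)C[C@H](CO)[C@H]2CO)ccc1OCc1ccccc1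
F4 | step 5 | methyl (3S)-2-[4-(benzyloxy)-3,5-dimethoxybenzoyl]-3-[4-(benzyloxy)-3-methoxyphenyl]-5-oxopentanoate (epimers at C2; in equilibrium with its cyclic hemiacetal) | COC(=O)C(C(=O)c1cc(OC)c(OCc2ccccc2)c(OC)c1)[C@H](CC=O)c1ccc(OCc2ccccc2)c(OC)c1
F5 | step 5 | methyl (3R)-2-[4-(benzyloxy)-3,5-dimethoxybenzoyl]-3-[4-(benzyloxy)-3-methoxyphenyl]-2-bromo-5-oxopentanoate (epimers at C2) | COC(=O)C(Br)(C(=O)c1cc(OC)c(OCc2ccccc2)c(OC)c1)[C@H](CC=O)c1ccc(OCc2ccccc2)c(OC)c1
F6 | step 8 | dimethyl (1R,2S)-7-(benzyloxy)-1-[4-(benzyloxy)-3-methoxyphenyl]-4-hydroxy-6,8-dimethoxy-1,2,3,4-tetrahydronaphthalene-2,3-dicarboxylate (epimers at C3 and C4) | COc1cc([C@@H]2c3c(cc(OC)c(OCc4ccccc4)c3OC)C(O)C(C(=O)OC)[C@H]2C(=O)OC)ccc1OCc1ccccc1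
A1 | alternative 1 | (3S,4S)-3-[4-(benzyloxy)-3,5-dimethoxybenzyl]-4-{[4-(benzyloxy)-3-methoxyphenyl](hydroxy)methyl}oxolan-2-one (either carbinol epimer) | O=C1OC[C@@H](C(O)c2ccc(OCc3ccccc3)c(OC)c2)[C@@H]1Cc1cc(OC)c(OCc2ccccc2)c(OC)c1
A2 | alternative 2 | 6-(benzyloxy)-1-[4-(benzyloxy)-3-methoxyphenyl]-5,7-dimethoxy-1,3-dihydro-2-benzothiophene 2,2-dioxide (racemic) | COc1cc(C2c3c(cc(OC)c(OCc4ccccc4)c3OC)CS2(=O)=O)ccc1OCc1ccccc1
A3 | alternative 2 | 2-(benzyloxy)-6-{(Z)-[4-(benzyloxy)-3-methoxyphenyl]methylidene}-1,3-dimethoxy-5-methylidenecyclohexa-1,3-diene | C=C1C=C(OC)C(OCc2ccccc2)=C(OC)/C1=C\c1ccc(OCc2ccccc2)c(OC)c1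
A4 | alternative 3 | dimethyl rac-(1R,2S)-7-hydroxy-1-(4-hydroxy-3-methoxyphenyl)-6,8-dimethoxy-1,2-dihydronaphthalene-2,3-dicarboxylate (one enantiomer drawn) | COc1cc([C@@H]2c3c(cc(OC)c(O)c3OC)C=C(C(=O)OC)[C@H]2C(=O)OC)ccc1O
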